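The ring atoms are C1 (C=CH2), C2 (CH–CH2Ar), C3 (CMe2), C4 and C5 (CH2) and C6 (CHOH). The cyclohexane is disconnected across C4–C5 and C1–C6, a formal [4+2] that removes C5–C6 as a vinylboronate. In one radical chain, a neopentyl radical at C4 adds to vinyl-Bpin. The α-boryl radical at C6 then closes 6-exo-dig onto a terminal alkyne. This gives the ring, the exocyclic methylene and a C6–B bond that is oxidised to C6–OH. The step exploits quaternary C3 (the C4 radical cannot rearrange or close a smaller ring, and closure gains gem-dialkyl acceleration) and the C6(O)–C1(=CH2) allylic array. The precursor is an acyclic enantiopure iodoalkyne. Protected 6-iodoluteolin is attached afterwards by Negishi coupling.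

Key step: step 7

Remark: 10 and 11 are carried on purpose as mixtures of C6 epimers, and steps 8 and 9 convert both into one configuration. Every other stereocentre is single throughout.

Step 1
Reactants: 1 methyl 3,3-dimethylpent-4-enoate
Product: 2 3,3-dimethylpent-4-enal
Conditions: DIBAL-H (1.05 equiv), CH2Cl2, −78 °C; aq. Rochelle salt
Reagents that add atoms: none
Why: Partial ester reduction with DIBAL-H, in which the tetrahedral aluminium hemiacetal should persist at −78 °C so that the aldehyde is released only after the hydride is quenched.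

Step 2
Reactants: 2 3,3-dimethylpent-4-enal, 3 formaldehyde (37% aqueous)
Product: 4 (R)-2-(hydroxymethyl)-3,3-dimethylpent-4-enal
Conditions: (S)-α,α-diphenylprolinol trimethylsilyl ether (20 mol%), pH 7 phosphate buffer, toluene, rt
Reagents that add atoms: none
Why: Enamine-catalysed asymmetric α-hydroxymethylation (cross-aldol reaction with formaldehyde), in which the diphenyl(silyloxy)methyl group shields one face of the E-enamine of 2, so formaldehyde should add from the open face and set C2 as (R) in 4, which is the spatial arrangement of C2 in the target.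

Step 3
Reactants: 4 (R)-2-(hydroxymethyl)-3,3-dimethylpent-4-enal
Product: 5 (R)-2-{[(tert-butyldimethylsilyl)oxy]methyl}-3,3-dimethylpent-4-enal
Conditions: TBSCl, imidazole, CH2Cl2, 0 °C
Reagents that add atoms: tert-butyldimethylsilyl chloride, C[Si](C)(Cl)C(C)(C)C
Why: Imidazole-promoted O-silylation, which blocks retro-aldol cleavage and dehydration of the β-hydroxy aldehyde without touching C2.

Step 4
Reactants: 5 (R)-2-{[(tert-butyldimethylsilyl)oxy]methyl}-3,3-dimethylpent-4-enal
Product: 6 (R)-tert-butyl[(2-ethynyl-3,3-dimethylpent-4-en-1-yl)oxy]dimethylsilane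
Conditions: Ohira–Bestmann reagent, K2CO3, MeOH, 0 °C to rt
Reagents that add atoms: dimethyl (1-diazo-2-oxopropyl)phosphonate, COP(=O)(OC)C(=[N+]=[N-])C(C)=O
Why: Seyferth–Gilbert homologation in the Ohira–Bestmann variant, in which the diazophosphonate anion olefinates the aldehyde and the alkylidene carbene rearranges to the terminal alkyne under base mild enough to leave the hindered centre C2 and the silyl ether intact.

Step 5
Reactants: 6 (R)-tert-butyl[(2-ethynyl-3,3-dimethylpent-4-en-1-yl)oxy]dimethylsilane
Product: 7 (R)-3-{[(tert-butyldimethylsilyl)oxy]methyl}-2,2-dimethylpent-4-yn-1-ol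
Conditions: O3, CH2Cl2/MeOH, −78 °C (Sudan Red 7B end point); then NaBH4, −78 °C to rt
Reagents that add atoms: ozone, [O-][O+]=O
Why: Chemoselective ozonolysis with reductive work-up, in which the monosubstituted alkene reacts far faster with ozone than the terminal alkyne and NaBH4 reduces the neopentyl aldehyde to the C4 alcohol.

Step 6
Reactants: 7 (R)-3-{[(tert-butyldimethylsilyl)oxy]methyl}-2,2-dimethylpent-4-yn-1-ol
Product: 8 (R)-tert-butyl[(2-ethynyl-4-iodo-3,3-dimethylbutyl)oxy]dimethylsilane
Conditions: I2, PPh3, imidazole, toluene, 90 °C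
Reagents that add atoms: iodine, II
Why: Appel-type iodination, in which iodide displaces the alkoxyphosphonium group in an SN2 reaction that needs heat at the neopentyl carbon C4 but cannot eliminate because C3 bears no hydrogen.

Step 7
Reactants: 8 (R)-tert-butyl[(2-ethynyl-4-iodo-3,3-dimethylbutyl)oxy]dimethylsilane, 9 vinylboronic acid pinacol ester
Product: 11 (3S)-3-{[(tert-butyldimethylsilyl)oxy]methyl}-4,4-dimethyl-2-methylidenecyclohexan-1-ol (both epimers at the carbinol carbon C6), via allylic pinacol boronate 10 (not isolated)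
Conditions: 9 (10 equiv), (Me3Si)3SiH + AIBN (syringe pump), PhH (0.02 M), 80 °C; evaporate; then H2O2, NaOH, THF/H2O, 0 °C
Reagents that add atoms: hydrogen peroxide, OO
Why: (Me3Si)3Si• abstracts iodine from 8, the nucleophilic neopentyl radical at C4 (no viable 4-exo or 5-endo closure) adds to the CH2 terminus of 9 (C4–C5), and the α-boryl radical at C6 attacks the inner alkyne carbon C1 (C1–C6) to give a vinyl radical that takes hydrogen from the silane, so the ring, the exocyclic methylene and the C6–B bond arise in one chain process before alkaline H2O2 turns C–B into C–OH with retention. The closest known reaction type is the radical [4+2] annulation, that is, Giese addition to a vinylboronate followed by cyclisation of the adduct radical onto a tethered alkyne. The one ring closes in the 6-exo-dig mode, accelerated by the gem-dimethyl group at C3 and the branch at C2. C2 is not touched, and the new centre C6 stands only under weak 1,3-control by C2 in a chair-like transition state and is expected as a mixture of epimers, which is accepted because steps 8 and 9 funnel both into one configuration. The step needs addition to 9 before reduction of the C4 radical, ring closure before reduction, 1,5-hydrogen transfer from C2–H or telomerisation of the C6 radical, and exo rather than 7-endo attack. Excess 9, slow addition of the poor hydrogen donor, high dilution and the Thorpe–Ingold effect should secure these.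

Step 8
Reactants: 11 (3S)-3-{[(tert-butyldimethylsilyl)oxy]methyl}-4,4-dimethyl-2-methylidenecyclohexan-1-ol (both C6 epimers)
Product: 12 (S)-3-{[(tert-butyldimethylsilyl)oxy]methyl}-4,4-dimethyl-2-methylidenecyclohexan-1-one
Conditions: Dess–Martin periodinane, CH2Cl2, 0 °C; used at once
Reagents that add atoms: none
Why: Dess–Martin oxidation, which converts both allylic alcohol epimers into one enone under near-neutral conditions that should neither move the exocyclic double bond into the ring nor affect C2.

Step 9
Reactants: 12 (S)-3-{[(tert-butyldimethylsilyl)oxy]methyl}-4,4-dimethyl-2-methylidenecyclohexan-1-one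
Product: 13 (1S,3S)-3-{[(tert-butyldimethylsilyl)oxy]methyl}-4,4-dimethyl-2-methylidenecyclohexan-1-ol
Conditions: (R)-2-methyl-CBS-oxazaborolidine (30 mol%), catecholborane, toluene, −78 °C
Reagents that add atoms: none
Why: Corey–Bakshi–Shibata reduction, in which the ketone binds the catalyst boron with the α-methylene-bearing side as the large group and the coordinated borane delivers hydride 1,2 to one face, so C6 should be set as (S), trans to the C2 side chain, by reagent control that matches the equatorial approach preferred by bulky hydride donors.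

Step 10
Reactants: 13 (1S,3S)-3-{[(tert-butyldimethylsilyl)oxy]methyl}-4,4-dimethyl-2-methylidenecyclohexan-1-ol
Product: 14 tert-butyl{[(1S,3S)-6,6-dimethyl-2-methylidene-3-(triisopropylsilyloxy)cyclohexyl]methoxy}dimethylsilane
Conditions: TIPSOTf, 2,6-lutidine, CH2Cl2, 0 °C
Reagents that add atoms: triisopropylsilyl trifluoromethanesulfonate, CC(C)[Si](OS(=O)(=O)C(F)(F)F)(C(C)C)C(C)C
Why: Silyl triflate silylation of the secondary allylic alcohol, which gives an ether that palladium(0) cannot ionise and that outlasts removal of the primary TBS group.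

Step 11
Reactants: 14 tert-butyl{[(1S,3S)-6,6-dimethyl-2-methylidene-3-(triisopropylsilyloxy)cyclohexyl]methoxy}dimethylsilane
Product: 15 [(1S,3S)-6,6-dimethyl-2-methylidene-3-(triisopropylsilyloxy)cyclohexyl]methanol
Conditions: CSA (10 mol%), MeOH/CH2Cl2, 0 °C
Reagents that add atoms: none
Why: Acid-catalysed methanolysis of a silyl ether, in which the primary TBS ether is cleaved much faster than the hindered secondary TIPS ether.

Step 12
Reactants: 15 [(1S,3S)-6,6-dimethyl-2-methylidene-3-(triisopropylsilyloxy)cyclohexyl]methanol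
Product: 16 {[(1S,3S)-3-(iodomethyl)-4,4-dimethyl-2-methylidenecyclohexyl]oxy}triisopropylsilane
Conditions: I2, PPh3, imidazole, CH2Cl2, 0 °C to rt
Reagents that add atoms: iodine, II
Why: Appel-type iodination by SN2 displacement at the primary carbon, which involves no stereocentre and leaves the alkene and the TIPS ether intact under imidazole buffering.

Step 13
Reactants: 17 luteolin
Product: 18 7,3',4'-tris-O-(tert-butyldimethylsilyl)luteolin
Conditions: TBSCl (3.3 equiv), imidazole, DMF, rt
Reagents that add atoms: tert-butyldimethylsilyl chloride, C[Si](C)(Cl)C(C)(C)C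
Why: Selective O-silylation, in which the 5-OH is hydrogen-bonded to the C4 carbonyl and should stay free while the three other phenols react.

Step 14
Reactants: 18 7,3',4'-tris-O-(tert-butyldimethylsilyl)luteolin
Product: 19 6-iodo-7,3',4'-tris-O-(tert-butyldimethylsilyl)luteolin
Conditions: BnMe3N·ICl2 (1.05 equiv), CaCO3, CH2Cl2/MeOH, rt
Reagents that add atoms: benzyltrimethylammonium dichloroiodate, C[N+](C)(C)Cc1ccccc1.Cl[I-]Cl
Why: Electrophilic aromatic iodination, in which the free 5-OH of a 7-O-protected 5,7-dioxygenated flavone directs the iodonium source to the ortho position C6 of the most electron-rich ring while CaCO3 removes HCl.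

Step 15
Reactants: 19 6-iodo-7,3',4'-tris-O-(tert-butyldimethylsilyl)luteolin
Product: 20 5-O-acetyl-6-iodo-7,3',4'-tris-O-(tert-butyldimethylsilyl)luteolin
Conditions: Ac2O, Et3N, DMAP (cat.), CH2Cl2, rt
Reagents that add atoms: acetic anhydride, CC(=O)OC(C)=O
Why: DMAP-catalysed acetylation, which removes the last acidic proton with a small group that an organozinc tolerates and that makes the aryl iodide more electron-poor.

Step 16
Reactants: 16 {[(1S,3S)-3-(iodomethyl)-4,4-dimethyl-2-methylidenecyclohexyl]oxy}triisopropylsilane, 20 5-O-acetyl-6-iodo-7,3',4'-tris-O-(tert-butyldimethylsilyl)luteolin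
Product: 22 5-O-acetyl-7,3',4'-tris-O-(tert-butyldimethylsilyl) derivative of the target's triisopropylsilyl ether, via alkylzinc iodide 21 (not isolated)
Conditions: Zn dust, LiCl, THF, 40 °C; then 20, Pd-PEPPSI-IPent (5 mol%), THF/NMP, 50 °C
Reagents that add atoms: none
Why: Negishi coupling, in which zinc inserts into the primary C–I bond and a bulky N-heterocyclic-carbene palladium catalyst should add to the di-ortho-substituted aryl iodide and eliminate reductively faster than β-hydride loss, so C2 and C6 stay untouched and the acetate, silyl ethers and chromone survive the mild organozinc.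

Step 17
Reactants: 22 5-O-acetyl-7,3',4'-tris-O-(tert-butyldimethylsilyl) derivative of the target's triisopropylsilyl ether
Product: 23 target
Conditions: TBAF (6 equiv), THF, 0 °C to rt, Ar; then MeOH, K2CO3 (cat.), rt; pH 6 phosphate buffer
Reagents that add atoms: none
Why: Fluoride-induced desilylation followed by base-catalysed transesterification of the aryl acetate, so all five protecting groups fall without acid, which avoids addition of the C5 or C7 phenol to the exocyclic alkene and ionisation of the allylic alcohol.

Compound list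
1 | methyl 3,3-dimethylpent-4-enoate | COC(=O)CC(C)(C)C=C | starting material
2 | 3,3-dimethylpent-4-enal | O=CCC(C)(C)C=C | intermediate
3 | formaldehyde | C=O | starting material
4 | (R)-2-(hydroxymethyl)-3,3-dimethylpent-4-enal | O=C[C@@H](CO)C(C)(C)C=C | intermediate
5 | (R)-2-{[(tert-butyldimethylsilyl)oxy]methyl}-3,3-dimethylpent-4-enal | O=C[C@@H](CO[Si](C)(C)C(C)(C)C)C(C)(C)C=C | intermediate
6 | (R)-tert-butyl[(2-ethynyl-3,3-dimethylpent-4-en-1-yl)oxy]dimethylsilane | C#C[C@@H](CO[Si](C)(C)C(C)(C)C)C(C)(C)C=C | intermediate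
7 | (R)-3-{[(tert-butyldimethylsilyl)oxy]methyl}-2,2-dimethylpent-4-yn-1-ol | C#C[C@@H](CO[Si](C)(C)C(C)(C)C)C(C)(C)CO | intermediate
8 | (R)-tert-butyl[(2-ethynyl-4-iodo-3,3-dimethylbutyl)oxy]dimethylsilane | C#C[C@@H](CO[Si](C)(C)C(C)(C)C)C(C)(C)CI | intermediate
9 | vinylboronic acid pinacol ester | C=CB1OC(C)(C)C(C)(C)O1 | starting material
10 | 2-[(3S)-3-{[(tert-butyldimethylsilyl)oxy]methyl}-4,4-dimethyl-2-methylidenecyclohexyl]-4,4,5,5-tetramethyl-1,3,2-dioxaborolane (both C6 epimers, not isolated) | C=C1[C@@H](CO[Si](C)(C)C(C)(C)C)C(C)(C)CCC1B2OC(C)(C)C(C)(C)O2 | intermediate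
11 | (3S)-3-{[(tert-butyldimethylsilyl)oxy]methyl}-4,4-dimethyl-2-methylidenecyclohexan-1-ol (both C6 epimers) | C=C1[C@@H](CO[Si](C)(C)C(C)(C)C)C(C)(C)CCC1O | intermediate
12 | (S)-3-{[(tert-butyldimethylsilyl)oxy]methyl}-4,4-dimethyl-2-methylidenecyclohexan-1-one | C=C1[C@@H](CO[Si](C)(C)C(C)(C)C)C(C)(C)CCC1=O | intermediate
13 | (1S,3S)-3-{[(tert-butyldimethylsilyl)oxy]methyl}-4,4-dimethyl-2-methylidenecyclohexan-1-ol | C=C1[C@@H](CO[Si](C)(C)C(C)(C)C)C(C)(C)CC[C@@H]1O | intermediate
14 | tert-butyl{[(1S,3S)-6,6-dimethyl-2-methylidene-3-(triisopropylsilyloxy)cyclohexyl]methoxy}dimethylsilane | C=C1[C@@H](CO[Si](C)(C)C(C)(C)C)C(C)(C)CC[C@@H]1O[Si](C(C)C)(C(C)C)C(C)C | intermediate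
15 | [(1S,3S)-6,6-dimethyl-2-methylidene-3-(triisopropylsilyloxy)cyclohexyl]methanol | C=C1[C@@H](CO)C(C)(C)CC[C@@H]1O[Si](C(C)C)(C(C)C)C(C)C | intermediate
16 | {[(1S,3S)-3-(iodomethyl)-4,4-dimethyl-2-methylidenecyclohexyl]oxy}triisopropylsilane | C=C1[C@@H](CI)C(C)(C)CC[C@@H]1O[Si](C(C)C)(C(C)C)C(C)C | intermediate
17 | luteolin | O=c1cc(-c2ccc(O)c(O)c2)oc2cc(O)cc(O)c12 | starting material
18 | 7,3',4'-tris-O-(tert-butyldimethylsilyl)luteolin | O=c1cc(-c2ccc(O[Si](C)(C)C(C)(C)C)c(O[Si](C)(C)C(C)(C)C)c2)oc2cc(O[Si](C)(C)C(C)(C)C)cc(O)c12 | intermediate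
19 | 6-iodo-7,3',4'-tris-O-(tert-butyldimethylsilyl)luteolin | O=c1cc(-c2ccc(O[Si](C)(C)C(C)(C)C)c(O[Si](C)(C)C(C)(C)C)c2)oc2cc(O[Si](C)(C)C(C)(C)C)c(I)c(O)c12 | intermediate
20 | 5-O-acetyl-6-iodo-7,3',4'-tris-O-(tert-butyldimethylsilyl)luteolin | O=c1cc(-c2ccc(O[Si](C)(C)C(C)(C)C)c(O[Si](C)(C)C(C)(C)C)c2)oc2cc(O[Si](C)(C)C(C)(C)C)c(I)c(OC(C)=O)c12 | intermediate
21 | {[(1S,3S)-6,6-dimethyl-2-methylidene-3-(triisopropylsilyloxy)cyclohexyl]methyl}zinc iodide (not isolated) | C=C1[C@@H](C[Zn]I)C(C)(C)CC[C@@H]1O[Si](C(C)C)(C(C)C)C(C)C | intermediate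
22 | 5-O-acetyl-7,3',4'-tris-O-(tert-butyldimethylsilyl) derivative of the target's triisopropylsilyl ether | C=C1[C@@H](Cc2c(O[Si](C)(C)C(C)(C)C)cc3oc(-c4ccc(O[Si](C)(C)C(C)(C)C)c(O[Si](C)(C)C(C)(C)C)c4)cc(=O)c3c2OC(C)=O)C(C)(C)CC[C@@H]1O[Si](C(C)C)(C(C)C)C(C)C | intermediate
23 | target | C=C1[C@@H](Cc2c(O)cc3oc(-c4ccc(O)c(O)c4)cc(=O)c3c2O)C(C)(C)CC[C@@H]1O | target

Total step count: 17. Longest linear sequence: 14 steps (steps 1–12, 16 and 17).

Steps most likely to fail

Step 7. The 6-exo-dig closure of the C6 radical is slow. Premature hydrogen transfer to the C4 or C6 radical, 1,5-hydrogen transfer from C2–H, telomerisation with 9 or 7-endo attack may outrun it. The fallback builds the two bonds one after the other with polar and nickel chemistry.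
- It sets out from 8. Iodine–lithium exchange (t-BuLi, the first equivalent deprotonating the alkyne) and opening of ethylene oxide would give (S)-5-{[(tert-butyldimethylsilyl)oxy]methyl}-4,4-dimethylhept-6-yn-1-ol F1, which forms the C4–C5 bond.
- Dess–Martin oxidation would give the ynal F2.
- Nickel(0)/N-heterocyclic-carbene-catalysed reductive alkyne–aldehyde cyclisation with Et3SiH would give the triethylsilyl ether F3, which forms the C1–C6 bond and the exocyclic methylene.
- PPTS in MeOH would remove the triethylsilyl group selectively, and the route is rejoined at 11.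

Step 16. Oxidative addition at the doubly ortho-substituted C6–I bond may be so slow that protonation of the organozinc and β-hydride elimination from the alkylpalladium species take over. The fallback reverses the polarity and changes the metal.
- It sets out from 20. Zinc insertion (Zn, LiCl) would give the arylzinc iodide F6.
- F6 would be coupled with the alkyl iodide 16 under nickel/terpyridine catalysis, in which the alkyl halide is activated as a radical and the hindered arene enters only by transmetalation. The route is rejoined at 22.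

Step 9. Conjugate reduction or hydroboration of the exocyclic methylene, dimerisation of the enone, or poor facial selectivity through a mismatch of catalyst and substrate may intervene. The fallback replaces reagent control by substrate control plus inversion.
- It sets out from 12. Luche reduction (axial hydride attack) would give the cis alcohol F4.
- Mitsunobu reaction with 4-nitrobenzoic acid would invert C6 to the trans 4-nitrobenzoate F5.
- K2CO3 in MeOH would release the alcohol, and the route is rejoined at 13.

Further compounds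
F1 | step 7 | (S)-5-{[(tert-butyldimethylsilyl)oxy]methyl}-4,4-dimethylhept-6-yn-1-ol | C#C[C@@H](CO[Si](C)(C)C(C)(C)C)C(C)(C)CCCO
F2 | step 7 | (S)-5-{[(tert-butyldimethylsilyl)oxy]methyl}-4,4-dimethylhept-6-ynal | C#C[C@@H](CO[Si](C)(C)C(C)(C)C)C(C)(C)CCC=O
F3 | step 7 | tert-butyl{[(1S)-6,6-dimethyl-2-methylidene-3-(triethylsilyloxy)cyclohexyl]methoxy}dimethylsilane (C6 epimers) | C=C1[C@@H](CO[Si](C)(C)C(C)(C)C)C(C)(C)CCC1O[Si](CC)(CC)CC
F4 | step 9 | (1R,3S)-3-{[(tert-butyldimethylsilyl)oxy]methyl}-4,4-dimethyl-2-methylidenecyclohexan-1-ol | C=C1[C@@H](CO[Si](C)(C)C(C)(C)C)C(C)(C)CC[C@H]1O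
F5 | step 9 | (1S,3S)-3-{[(tert-butyldimethylsilyl)oxy]methyl}-4,4-dimethyl-2-methylidenecyclohexyl 4-nitrobenzoate | C=C1[C@@H](CO[Si](C)(C)C(C)(C)C)C(C)(C)CC[C@@H]1OC(=O)c1ccc([N+](=O)[O-])cc1
F6 | step 16 | [5-acetoxy-7,3',4'-tris(tert-butyldimethylsilyloxy)flavon-6-yl]zinc iodide | CC(=O)Oc1c([Zn]I)c(O[Si](C)(C)C(C)(C)C)cc2oc(-c3ccc(O[Si](C)(C)C(C)(C)C)c(O[Si](C)(C)C(C)(C)C)c3)cc(=O)c12
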